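**Retrosynthetic overview**
1. Sceptrin ⇒ its bis(imidazo[1,2-a]pyrimidine) form. Each 2-aminoimidazole is carried as a purchased bicycle, and hydrazine excises the pyrimidine ring at the very end.
2. Cyclobutane ⇒ two identical, fully functionalised hymenidin surrogates. One intermolecular head-to-head [2+2] homodimerisation mirrors the proposed hymenidin → sceptrin biogenesis. A chiral phosphoric acid assembles the two monomers, so both C–C bonds and all four stereocentres form in one enantioselective step.
3. Hymenidin surrogate ⇒ 3-bromoimidazo[1,2-a]pyrimidine plus the (E)-alkenyl boronate of an N-propargyl amide (one-pot hydroboration/Suzuki).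
4. N-Propargyl amide ⇒ 4-bromo-2-(trichloroacetyl)pyrrole plus propargylamine.
5. Ring order: the pyrrole and imidazole rings are purchased, the cyclobutane is the only ring made (third step), and the pyrimidine masks are opened last.

Assumption: the sense of induction of the chiral acid cannot be assigned in advance, so whichever of the two equally available TRIP enantiomers gives the drawn product is used, as judged from the first run; sceptrin is delivered as the free base drawn.

Abbreviations: HBpin is pinacolborane. TRIP is 3,3′-bis(2,4,6-triisopropylphenyl)-1,1′-binaphthyl-2,2′-diyl hydrogen phosphate.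

**Step 1**
Reactants: 1 (4-bromo-2-(trichloroacetyl)-1H-pyrrole) and 2 (propargylamine)
Product: 3 4-bromo-N-(prop-2-yn-1-yl)-1H-pyrrole-2-carboxamide
Conditions: MeCN, rt, 16 h
Reagents that add atoms: none
Why: Haloform-type aminolysis, in which the trichloromethyl ketone acts as an acid-chloride surrogate (CCl3 leaves as CHCl3) and acylates the primary amine at rt without base or pyrrole N-protection; no stereocentre is formed.

**Step 2**
Reactants: 3 (4-bromo-N-(prop-2-yn-1-yl)-1H-pyrrole-2-carboxamide) and 4 (3-bromoimidazo[1,2-a]pyrimidine)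
Product: 6 (E)-4-bromo-N-[3-(imidazo[1,2-a]pyrimidin-3-yl)prop-2-en-1-yl]-1H-pyrrole-2-carboxamide (hymenidin surrogate), via (E)-alkenyl pinacol boronate 5 (not isolated)
Conditions: HBpin (3 equiv), Cp2ZrHCl (10 mol %), Et3N (10 mol %), THF, 60 °C; then 4 (1.1 equiv), Pd(dppf)Cl2 (5 mol %), K3PO4, dioxane/H2O, 70 °C, one pot
Reagents that add atoms: pinacolborane, CC1(C)OBOC1(C)C (its boryl group is carried by 5 and lost again in the coupling)
Why: Zr-catalysed syn-hydroboration of the terminal alkyne puts boron on the terminus and fixes the E geometry, and the Suzuki–Miyaura coupling then proceeds with retention at the more reactive C3–Br of the π-deficient bicycle 4 rather than at the electron-rich, partly deprotonated 4-bromopyrrole (excess HBpin covers transient N–H borylation, which water reverses).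

**Step 3**
Reactants: 6 (hymenidin surrogate, two molecules)
Product: 7 N,N′-{[(1R,2R,3S,4S)-3,4-bis(imidazo[1,2-a]pyrimidin-3-yl)cyclobutane-1,2-diyl]bis(methylene)}bis(4-bromo-1H-pyrrole-2-carboxamide) (masked sceptrin, all-trans, C2-symmetric)
Conditions: fac-Ir(ppy)3 (2 mol %), TRIP (50 mol %, the enantiomer that delivers the (1R,2R,3S,4S) dimer; recovered on work-up), CH2Cl2 (0.05 M), 450 nm LED, −40 °C, Ar, 48 h
Reagents that add atoms: none
Why: Proposed new method: an enantioselective version of the triplet-sensitised head-to-head [2+2] photodimerisation that copies the biogenetic dimerisation, in which the acid protonates N1 of one molecule of 6 and the phosphate oxygens accept the amide/pyrrole N–H bonds of a second molecule (exactly the heteroaryl/amidomethyl pair that ends up 1,3-cis on one face of the all-trans product), so the short-lived alkene triplet is trapped by the pre-associated partner on one face only; the first bond joins the two alkene carbons next to CH2N and leaves both radical centres heterobenzylic, and closure after intersystem crossing places all four substituents trans, which sets (1R,2R,3S,4S) in one event, while half an equivalent of acid keeps one proton per reacting pair although the product is as basic as the monomer; the closest known reaction types are the racemic Ir-sensitised dimerisation of vinyl heteroarenes and the chiral-phosphoric-acid/Ir-sensitised enantioselective [2+2] photocycloaddition of acyclic vinylpyridines with N–H amide alkenes through a hydrogen-bonded ternary complex.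

**Step 4**
Reactants: 7 (masked sceptrin)
Product: 8 sceptrin, N,N′-{[(1R,2R,3S,4S)-3,4-bis(2-amino-1H-imidazol-5-yl)cyclobutane-1,2-diyl]bis(methylene)}bis(4-bromo-1H-pyrrole-2-carboxamide)
Conditions: N2H4·H2O (20 equiv), EtOH, 80 °C, 12 h; C18 chromatography, basic resin
Reagents that add atoms: none
Why: Hydrazinolysis of the imidazo[1,2-a]pyrimidine (addition, ring opening, ring closure; the standard unmasking of 2-aminoimidazoles), in which hydrazine adds at C5/C7 and removes C5–C7 as pyrazole, leaving N8 as the exocyclic NH2 and N4 as the ring N–H, while the secondary pyrrole amides, the C–Br bonds and the four stereocentres (already the all-trans thermodynamic arrangement, far below the temperature of the thermal sceptrin rearrangement) are untouched.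

**Compound list**
1 | 4-bromo-2-(trichloroacetyl)-1H-pyrrole | O=C(c1cc(Br)c[nH]1)C(Cl)(Cl)Cl | starting material
2 | propargylamine (prop-2-yn-1-amine) | C#CCN | starting material
3 | 4-bromo-N-(prop-2-yn-1-yl)-1H-pyrrole-2-carboxamide | C#CCNC(=O)c1cc(Br)c[nH]1 | intermediate
4 | 3-bromoimidazo[1,2-a]pyrimidine | Brc1cnc2ncccn12 | starting material
5 | 4-bromo-N-[(E)-3-(4,4,5,5-tetramethyl-1,3,2-dioxaborolan-2-yl)prop-2-en-1-yl]-1H-pyrrole-2-carboxamide (not isolated) | CC1(C)OB(/C=C/CNC(=O)c2cc(Br)c[nH]2)OC1(C)C | intermediate
6 | (E)-4-bromo-N-[3-(imidazo[1,2-a]pyrimidin-3-yl)prop-2-en-1-yl]-1H-pyrrole-2-carboxamide | O=C(NC/C=C/c1cnc2ncccn12)c1cc(Br)c[nH]1 | intermediate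
7 | N,N′-{[(1R,2R,3S,4S)-3,4-bis(imidazo[1,2-a]pyrimidin-3-yl)cyclobutane-1,2-diyl]bis(methylene)}bis(4-bromo-1H-pyrrole-2-carboxamide) | c1cnc2ncc(n2c1)[C@H]3[C@H](CNC(=O)c4cc(Br)c[nH]4)[C@@H](CNC(=O)c4cc(Br)c[nH]4)[C@@H]3c5cnc6ncccn56 | intermediate
8 | sceptrin | Nc1ncc([C@H]2[C@H](CNC(=O)c3cc(Br)c[nH]3)[C@@H](CNC(=O)c3cc(Br)c[nH]3)[C@@H]2c2cnc(N)[nH]2)[nH]1 | target

**Total step count:** 4. **Longest linear sequence:** 4 (1 → 3 → 6 → 7 → 8).

**Three steps most likely to fail**

Step 3 carries the highest risk.
- Dimerisation outside the acid complex would erode the ee.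
- E/Z isomerisation wastes triplet energy.
- Excited Ir(ppy)3 could transfer an electron to the protonated heteroarene.
- A moderate ee would first be raised by recrystallising 7.

The fallback gives up catalytic induction. It sets out from 6 and comes back at 7. Compound 6 is irradiated with fac-Ir(ppy)3 alone in MeOH at rt, without any chiral acid. This gives the racemic all-trans head-to-head dimer, that is 7 together with the (1S,2S,3R,4R) mirror-image masked sceptrin F1. The two are separated by preparative SFC on an amylose-type chiral stationary phase, and 7 is carried on.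

Step 2 is the next risk.
- The pyrrole and amide N–H groups may quench the Zr–H/HBpin system.
- Pd may insert into, or protodebrominate, the pyrrole C–Br bond.

The fallback attaches the bromopyrrole only after all metal chemistry is done. It sets out from 2 and 4 and comes back at 6. Compound 2 is treated with Boc2O to give tert-butyl prop-2-yn-1-ylcarbamate F2. Zr-catalysed hydroboration with HBpin gives the isolated tert-butyl [(E)-3-(pinacolboryl)prop-2-en-1-yl]carbamate F3. Suzuki coupling with 4 (Pd(dppf)Cl2, K3PO4) gives tert-butyl [(E)-3-(imidazo[1,2-a]pyrimidin-3-yl)prop-2-en-1-yl]carbamate F4. TFA followed by basic work-up frees (E)-3-(imidazo[1,2-a]pyrimidin-3-yl)prop-2-en-1-amine F5. Acylation with 1 in MeCN delivers 6.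

Step 4 is the third risk.
- Hydrazine may attack the pyrrole amides.
- Hydrazine with trace metal may cause debromination.
- Compound 7 may be poorly soluble.
- The second pyrimidine cleavage may stall.

The fallback installs the pyrroles last, so hydrazine never meets them. It sets out from 2 and 4 through the carbamate F4 made as above, and comes back at 8. F4 is dimerised under the step 3 conditions, with the carbamate N–H serving as the hydrogen-bond donor to the phosphate. This gives di-tert-butyl {[(1R,2R,3S,4S)-3,4-bis(imidazo[1,2-a]pyrimidin-3-yl)cyclobutane-1,2-diyl]bis(methylene)}dicarbamate F6. Hydrazine hydrate in EtOH gives the bis(2-aminoimidazole) dicarbamate F7. TFA and then basic resin give (1R,2R,3S,4S)-1,2-bis(aminomethyl)-3,4-bis(2-amino-1H-imidazol-5-yl)cyclobutane F8. Two equivalents of 1 in DMF acylate only the primary alkylamines, because the delocalised 2-aminoimidazole nitrogens are far less nucleophilic. The product is 8.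

**Further compounds**
F1 | step 3 | N,N′-{[(1S,2S,3R,4R)-3,4-bis(imidazo[1,2-a]pyrimidin-3-yl)cyclobutane-1,2-diyl]bis(methylene)}bis(4-bromo-1H-pyrrole-2-carboxamide) (enantiomer of 7) | c1cnc2ncc(n2c1)[C@@H]3[C@@H](CNC(=O)c4cc(Br)c[nH]4)[C@H](CNC(=O)c4cc(Br)c[nH]4)[C@H]3c5cnc6ncccn56
F2 | step 2 | tert-butyl prop-2-yn-1-ylcarbamate | C#CCNC(=O)OC(C)(C)C
F3 | step 2 | tert-butyl [(E)-3-(4,4,5,5-tetramethyl-1,3,2-dioxaborolan-2-yl)prop-2-en-1-yl]carbamate | CC(C)(C)OC(=O)NC/C=C/B1OC(C)(C)C(C)(C)O1
F4 | step 2 | tert-butyl [(E)-3-(imidazo[1,2-a]pyrimidin-3-yl)prop-2-en-1-yl]carbamate | CC(C)(C)OC(=O)NC/C=C/c1cnc2ncccn12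
F5 | step 2 | (E)-3-(imidazo[1,2-a]pyrimidin-3-yl)prop-2-en-1-amine | NC/C=C/c1cnc2ncccn12
F6 | step 4 | di-tert-butyl {[(1R,2R,3S,4S)-3,4-bis(imidazo[1,2-a]pyrimidin-3-yl)cyclobutane-1,2-diyl]bis(methylene)}dicarbamate | c1cnc2ncc(n2c1)[C@H]3[C@H](CNC(=O)OC(C)(C)C)[C@@H](CNC(=O)OC(C)(C)C)[C@@H]3c5cnc6ncccn56
F7 | step 4 | di-tert-butyl {[(1R,2R,3S,4S)-3,4-bis(2-amino-1H-imidazol-5-yl)cyclobutane-1,2-diyl]bis(methylene)}dicarbamate | Nc1ncc([C@H]2[C@H](CNC(=O)OC(C)(C)C)[C@@H](CNC(=O)OC(C)(C)C)[C@@H]2c2cnc(N)[nH]2)[nH]1
F8 | step 4 | (1R,2R,3S,4S)-1,2-bis(aminomethyl)-3,4-bis(2-amino-1H-imidazol-5-yl)cyclobutane | Nc1ncc([C@H]2[C@H](CN)[C@@H](CN)[C@@H]2c2cnc(N)[nH]2)[nH]1
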